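At the last reading of the earlier runs, 8.00 min, the right-handed substrate stood below the left-handed one: 28.2 % against 37.8 % in the dawn run, and 29.7 % against 40.8 % in the dusk run. The new flask lies between them in charge.

| setting | dawn | dusk | flask |
|---|---|---|---|
| left-handed substrate | 0.34 mM | 0.75 mM | 0.50 mM |
| right-handed substrate | 0.34 mM | 0.75 mM | 0.50 mM |
| gas | 0.30 mM (held) | 0.30 mM (held) | 0.30 mM (held) |
| precatalyst | 35 µM | 35 µM | 35 µM |
| remark | run made earlier | run made earlier |  |
| time |  |  | 12 min |

| run | time / min | right-handed substrate / % | left-handed substrate / % |
|---|---|---|---|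
| dawn | 0.417 | 48.8 | 51.6 |
| dawn | 1.00 | 45.7 | 48.8 |
| dawn | 2.00 | 40.8 | 46.6 |
| dawn | 3.00 | 36.1 | 43.6 |
| dawn | 4.00 | 31.8 | 41.3 |
| dawn | 6.00 | 29.8 | 36.3 |
| dawn | 8.00 | 28.2 | 37.8 |
| dusk | 1.00 | 47.3 | 50.2 |
| dusk | 2.00 | 45.8 | 45.4 |
| dusk | 3.00 | 40.8 | 44.9 |
| dusk | 4.00 | 38.9 | 47.3 |
| dusk | 5.00 | 34.1 | 43.9 |
| dusk | 6.00 | 33.9 | 42.8 |
| dusk | 8.00 | 29.7 | 40.8 |

(scatter of a reading: 1 percentage point)

1. whether the excess of right-handed substrate over left-handed substrate among what is left of the two reaches 80 % by 12 min (yes / no)
2. the highest excess of right-handed substrate over left-handed substrate among what is left of the two up to 12 min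

- free catalyst is single-handed; left-handed substrate and right-handed substrate are mirror images of each other, charged as a racemate, each of them at the stated concentration
- the numbers in the tables scatter with a standard deviation of 1 percentage point
- at the start none of the gas is in solution

I followed one molecule of each substrate. Both meet the same free catalyst, so I assumed that the ratio s of their chances of being consumed stays constant while the amount of catalyst changes. Let f be the fraction of a substrate's own charge still left. Then ln f_S = s ln f_R, where S is the right-handed substrate and R the left-handed one. Each starts at half of the two together.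

The dawn run gave s = 2.05. The dusk run, as a second way, gave 2.56. They parted, so I looked for the weaker one. The left-handed substrate had lost 12 percentage points in the dawn run but 9.2 points in the dusk run, against a scatter of 1 point, so the dusk value rested on the smaller loss. Yet the dawn left-handed readings rose from 36.3 % at 6.00 min to 37.8 %, and a substrate being consumed does not rise. Neither value was clean, so I kept their mean, 2.30, as the selectivity factor.

Both values lay above one. With s above one, f_S stays below f_R once reaction starts. I therefore expected the excess of right over left to fall from zero, and its highest value to be the start.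

The forecast said no, with a top of 0 % (range 0 % to 1 %), noting that “what remains is enriched in left-handed substrate”. The flask gave no and 0 %, and the excess was already −2.62 % at 1.20 min.

    partner + precatalyst → free catalyst + spent reagent (k = 170 M⁻¹ s⁻¹)
    partner + catalyst intermediate A → free catalyst + left-handed product (k = 670 M⁻¹ s⁻¹)
    gas ⇌ partner, rate k3*(csat - [partner]) (kL = 0.0170 s⁻¹)
    free catalyst → spent catalyst (k = 0.0300 s⁻¹)
    free catalyst + right-handed substrate ⇌ catalyst intermediate B (K = 14000 M⁻¹, k = 3500 M⁻¹ s⁻¹)
    free catalyst + left-handed substrate ⇌ catalyst intermediate A (K = 1700 M⁻¹, k = 15000 M⁻¹ s⁻¹)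
    partner + catalyst intermediate B → free catalyst + right-handed product (k = 220 M⁻¹ s⁻¹)

At 12.0 min the flask kept 75 % of its left-handed substrate. Raised to the power s, that gave 51.6 % for the right-handed substrate, and the flask kept 52 %. A neighbouring flask was charged with 0.087 mM of precatalyst instead of 35 µM. It kept 55 % of its left-handed substrate, so the same power gave 25.6 % for the right-handed substrate, and that flask kept 27 %. Its top stayed 0 %, and its excess at 12.0 min stood at −35.0 %.

The runs are simulated from invented constants; noise was put on by code.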